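Removing the C10–C11 bond of the cyclobutane leaves the cyclohexenone ring (C4, C5, C11, C1, C2, C3) and the seven-membered ring (C4 to C10) fused through C4–C5. The C2=C3 alkene then sits exactly where a [4+2] cycloaddition would leave it. Everything therefore rests on one intramolecular Diels–Alder reaction across the five-atom tether C6–C10. A single heating forms C4–C5 and C1–C11, closes both rings and sets C4, C5 and C11. The precursor is a triene: an E-configured vinylketene methyl silyl acetal (C1–C4) tied through C10, the C9 dioxolane, C8 and C7(OTBS) to quaternary C6, whose Z-enoate (C5=C11) is locked as a δ-lactone.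

Key step: step 14

**Labels.** C1 is the ketone and C2=C3 the alkene (CH3 on C3). C4 and C5 are ring CH carbons, C6 is the quaternary carbon, C7 carries OAc, C8 is CH2, C9 carries O-senecioyl, C10 is the quaternary carbon with CH3, and C11 is the cyclobutane CH on C1. "Arm" is the CH2O carbon on C6. C12 is the carboxyl carbon that C11 carries up to step 15.

**Assumption.** In step 8 the (S)-ligand is taken to give the (7R) carbinol, by analogy with related iridium allylations. Should the sense be opposite, the commercial (R)-ligand is used and nothing else changes.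

**Design points**
- **Dienophile geometry.** The cis fusion at C4–C5 needs C6 endo.
  - An E-enoate would then have its ester exo, whereas a Z-enoate puts tether and carbonyl on the same side, so the favoured endo mode gives the cis fusion.
  - Tying the Z-ester to the arm oxygen keeps it planar, makes it more electrophilic, removes rotors and lets C6 choose the face.
  - The lactone also frees the arm hydroxyl on decarboxylation.
- **C10 source.** C10 comes from the (R)-hydroxy ester, with its carbonyl carbon becoming C9. This is the configuration in which A(1,3) strain places C9 on the diene face that must react.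
- **Diene storage.** The diene is stored as a (Z)-3-methyl-2-enoate until step 13, so C10 is never allylic next to a free carbonyl. One methyl and one TBS group replace two labile silyl groups.
- **Closing C10–C11.** An enolate on the C8 side would expel O7 or attack C11. O7 is therefore removed on purpose in step 18, which leaves C10 as the only enolisable site of the C9 carbonyl. O7 is put back in step 20.
- **Where each stereocentre is set.**
  - C6 in step 8.
  - C7 in step 8, erased in step 18 and set again in step 20.
  - C4 and C5 in step 14.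
  - C10 and C11 in step 19.
  - C9 in step 21.

## Route

Step 1
Reactants: 1 methyl (R)-3-hydroxy-2-methylpropanoate
Product: 2 (R)-3-hydroxy-N-methoxy-N,2-dimethylpropanamide
Conditions: MeNH(OMe)·HCl, iPrMgCl, THF, −20 °C
Reagents that add atoms: N,O-dimethylhydroxylamine hydrochloride, CNOC.Cl
Why: Weinreb amide formation by magnesium amide aminolysis of the ester, run cold so that the α-stereocentre (future C10) is not enolised.

Step 2
Reactants: 2 (R)-3-hydroxy-N-methoxy-N,2-dimethylpropanamide
Product: 3 (S)-3-iodo-N-methoxy-N,2-dimethylpropanamide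
Conditions: I2, PPh3, imidazole, CH2Cl2, 0 °C to rt
Reagents that add atoms: iodine, II
Why: Appel-type iodination is an SN2 displacement at the primary carbon (future C4) and leaves the neighbouring stereocentre untouched, the descriptor changing only through priorities.

Step 3
Reactants: 4 methyl but-2-ynoate
Product: 5 methyl (Z)-3-iodobut-2-enoate
Conditions: NaI, AcOH, 110 °C
Reagents that add atoms: sodium iodide, [Na+].[I-]
Why: Anti hydroiodination of the ynoate (conjugate addition of iodide, then protonation) gives the Z-β-iodoenoate, which fixes the later C4 cis to the C1 ester.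

Step 4
Reactants: 3 (S)-3-iodo-N-methoxy-N,2-dimethylpropanamide; 5 methyl (Z)-3-iodobut-2-enoate
Product: 7 methyl (2Z,5R)-6-[methoxy(methyl)amino]-3,5-dimethyl-6-oxohex-2-enoate, via alkylzinc iodide 6 (not isolated)
Conditions: Zn dust, LiCl, THF, rt; then 5, Pd(PPh3)4 (5 mol %), THF, rt to 40 °C
Reagents that add atoms: none
Why: Negishi coupling, in which zinc inserts into the primary iodide to give an alkylzinc whose β-stereocentre is configurationally stable and zerovalent palladium joins it to the alkenyl iodide with retention of the Z geometry.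

Step 5
Reactants: 7 methyl (2Z,5R)-6-[methoxy(methyl)amino]-3,5-dimethyl-6-oxohex-2-enoate; 8 vinylmagnesium bromide
Product: 9 methyl (2Z,5R)-3,5-dimethyl-6-oxoocta-2,7-dienoate
Conditions: THF, −78 to −20 °C; cold 1 M HCl quench
Reagents that add atoms: none
Why: Weinreb ketone synthesis, in which the chelated tetrahedral intermediate stops at the ketone and the hindered β,β-disubstituted enoate is much slower toward the Grignard reagent in the cold.

Step 6
Reactants: 9 methyl (2Z,5R)-3,5-dimethyl-6-oxoocta-2,7-dienoate
Product: 10 methyl (2Z,5R)-3,5-dimethyl-6-oxo-8-(pinacolatoboryl)oct-2-enoate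
Conditions: B2pin2, CuCl (5 mol %), DPEphos, NaOtBu (10 mol %), MeOH, THF, rt
Reagents that add atoms: bis(pinacolato)diboron, CC1(C)OB(OC1(C)C)B1OC(C)(C)C(C)(C)O1
Why: Copper-catalysed conjugate borylation selects the unhindered vinyl ketone over the β,β-disubstituted enoate and stores the future C7 hydroxyl as a C–B bond.

Step 7
Reactants: 10 methyl (2Z,5R)-3,5-dimethyl-6-oxo-8-(pinacolatoboryl)oct-2-enoate
Product: 12 methyl (2Z,5R)-5-[2-(2-hydroxyethyl)-1,3-dioxolan-2-yl]-3-methylhex-2-enoate, via boryl dioxolane 11 (not isolated)
Conditions: (Me3SiOCH2)2, Me3SiOTf (10 mol %), CH2Cl2, −78 to −20 °C, pyridine quench; then NaBO3·4H2O, THF/H2O, rt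
Reagents that add atoms: 1,2-bis(trimethylsilyloxy)ethane, C[Si](C)(C)OCCO[Si](C)(C)C; sodium perborate, [Na+].[Na+].O[B-]1(O)OO[B-](O)(O)OO1
Why: Noyori ketalisation under aprotic low-temperature conditions masks C9 without epimerising C10, and perborate oxidation of the primary C–B bond then gives the C7 alcohol.

Step 8
Reactants: 12 methyl (2Z,5R)-5-[2-(2-hydroxyethyl)-1,3-dioxolan-2-yl]-3-methylhex-2-enoate; 13 2-methyl-2-vinyloxirane (racemic)
Product: 14 anti-1,3-diol (6R,7R,10R) with C6 bearing CH3, CH2OH and vinyl
Conditions: cyclometalated π-allyliridium C,O-benzoate complex prepared from [Ir(cod)Cl]2, (S)-Tol-BINAP, 4-cyano-3-nitrobenzoic acid and allyl acetate (5 mol %), K3PO4 (5 mol %), THF, 60 °C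
Reagents that add atoms: none
Why: Iridium-catalysed transfer-hydrogenative tert-(hydroxy)prenylation, in which the alcohol is dehydrogenated to the aldehyde, the epoxide gives an (E)-σ-allyliridium species, and addition through a closed chair with CH2OH pseudo-equatorial sets C7 and quaternary C6 (OH anti to CH2OH) under ligand control, remote C10 having no influence.

Step 9
Reactants: 14 anti-1,3-diol (6R,7R,10R)
Product: 15 β-hydroxy aldehyde (6S,7R,10R) with C5 as CHO
Conditions: TEMPO (10 mol %), PhI(OAc)2, CH2Cl2, rt
Reagents that add atoms: none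
Why: Oxoammonium (TEMPO) oxidation takes the primary alcohol in preference to the hindered secondary one, and the aldehyde has no α-hydrogen so it can neither epimerise nor eliminate.

Step 10
Reactants: 15 β-hydroxy aldehyde (6S,7R,10R)
Product: 16 C7 TBS ether aldehyde (6S,7R,10R)
Conditions: TBSOTf, 2,6-lutidine, CH2Cl2, −78 to 0 °C
Reagents that add atoms: tert-butyldimethylsilyl triflate, CC(C)(C)[Si](C)(C)OS(=O)(=O)C(F)(F)F
Why: Silyl triflate silylation is strong enough for the neopentyl-type secondary alcohol, and the non-enolisable aldehyde and the ketone-derived dioxolane tolerate the buffered conditions.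

Step 11
Reactants: 16 C7 TBS ether aldehyde (6S,7R,10R); 17 methyl bis(2,2,2-trifluoroethyl)phosphonoacetate
Product: 18 bis-enoate (6R,7R,10R) with the new C5=C11 bond Z
Conditions: KN(SiMe3)2, 18-crown-6, THF, −78 °C
Reagents that add atoms: none
Why: Still–Gennari olefination, whose fast irreversible elimination from the kinetic adduct gives the Z-enoate and brings in C11 and C12.

Step 12
Reactants: 18 bis-enoate (6R,7R,10R)
Product: 21 α,β-unsaturated δ-lactone (6S,7R,10R), via neopentyl aldehyde 19 (not isolated), via hydroxy Z-enoate 20 (not isolated)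
Conditions: O3, CH2Cl2/MeOH, pyridine, −78 °C (Sudan Red 7B end point); NaBH4, −78 to 0 °C; then PPTS (cat.), CH2Cl2, rt
Reagents that add atoms: ozone, [O-][O+]=O
Why: Ozonolysis cleaves the only electron-rich alkene (the vinyl group) ahead of the two conjugated esters, borohydride reduces the resulting aldehyde, and the arm alcohol lactonises onto the Z-enoate to a six-membered ring that locks the dienophile geometry.

Step 13
Reactants: 21 α,β-unsaturated δ-lactone (6S,7R,10R)
Product: 23 triene: (3E)-vinylketene methyl TBS acetal tethered to the lactone (6S,7R,10R), via lithium dienolate 22 (not isolated)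
Conditions: LiN(iPr)2, TBSCl, DMPU, THF, −78 °C; pentane extraction, used crude
Reagents that add atoms: tert-butyldimethylsilyl chloride, CC(C)(C)[Si](C)(C)Cl
Why: Kinetic γ-deprotonation of a 3-methyl-2-enoate occurs at the γ-carbon syn to the ester carbonyl (here C4H2), bulky C10 turns away from the ester so that the new C3=C4 bond is E, O-silylation traps the dienolate, and the lactone offers no acidic hydrogen because C6 is quaternary.

Step 14
Reactants: 23 triene (6S,7R,10R)
Product: 24 cis-fused cycloadduct (1S,4S,5S,6S,7R,10R,11S) with H4, H5 and H11 on one face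
Conditions: toluene (0.005 M), BHT (cat.), propylene oxide (acid scavenger), silylated sealed vessel, 170 °C
Reagents that add atoms: none
Why: The reaction is a concerted but asynchronous normal-electron-demand [4+2] cycloaddition in which C4, the terminus with the largest HOMO coefficient of the 1,1-dioxygenated diene, bonds ahead to the β-carbon C5 of the unsaturated lactone while C1 closes on C11. The closest known reaction type is the thermal type 1 intramolecular Diels–Alder reaction of 1-oxygenated dienes with tethered enoates, of which five-atom tethers are the slow members, hence heat, high dilution and a lactone that is more electrophilic than an open-chain ester. The cyclohexene ring (C1, C2, C3, C4, C5, C11) is closed by the cycloaddition itself, and the seven-membered ring (C4 to C10) is closed as the fused ring spanned by the tether, sharing C4–C5. C5 and C11 are controlled by C6, because CH3 and C7 lie on opposite faces of the lactone ring, the diene can arrive only on the face that carries C7, and the ring-locked Z alkene places C6 and C12 cis. C4 is controlled by the E geometry of C3=C4 together with the endo arrangement (lactone carbonyl and C6 under the diene), which gives the cis fusion, and by C10, whose hydrogen eclipses the C3 methyl group (A(1,3) strain) so that C9 hangs on the diene face that meets the dienophile, while the extra ketal centre at C1 merely reflects the acetal geometry and vanishes in step 15. The step needs endo over exo and one pair of faces, regiochemistry being fixed by tether and polarity alike, and endo is secured because tether and carbonyl now sit on the same side of the alkene while C6, C7 and C10 favour the same folded conformer.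

Step 15
Reactants: 24 cis-fused cycloadduct
Product: 26 bicyclic enone with C11H2 and free arm CH2OH, via β-keto lactone 25 (not isolated)
Conditions: 0.5 M HCl, THF, 0 °C; crude, then H2O, DMSO, 130 °C
Reagents that add atoms: water, O
Why: Acid hydrolysis of the mixed silyl ketal unveils the C1 ketone in conjugation with C2=C3, and neutral Krapcho-type hydrolytic decarboxylation of the β-keto lactone then removes C12 and frees the arm alcohol without base that could epimerise the γ-carbon C4.

Step 16
Reactants: 26 bicyclic enone alcohol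
Product: 27 arm TBDPS ether
Conditions: TBDPSCl, imidazole, DMF, rt
Reagents that add atoms: tert-butyldiphenylsilyl chloride, CC(C)(C)[Si](Cl)(c1ccccc1)c1ccccc1
Why: Standard silylation of the only free hydroxyl gives an ether that outlasts acid, amide bases and copper salts in the next steps.

Step 17
Reactants: 27 arm TBDPS ether
Product: 28 β-hydroxy ketone (C7–OH, C9=O)
Conditions: 48% aq. HF, MeCN, 0 °C to rt
Reagents that add atoms: water, O
Why: Aqueous HF cleaves the secondary TBS ether and hydrolyses the dioxolane, while the far more acid-stable primary TBDPS ether stays.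

Step 18
Reactants: 28 β-hydroxy ketone
Product: 30 bicyclic bis-enone (C1 enone and C7=C8–C9=O), via C7 mesylate 29 (not isolated)
Conditions: MsCl, Et3N, CH2Cl2, 0 °C to rt
Reagents that add atoms: none
Why: Mesylation followed by E1cB elimination turns C8 into an sp2 carbon, so that the C9 carbonyl can afterwards be enolised only toward C10 and no β-leaving group remains.

Step 19
Reactants: 30 bicyclic bis-enone
Product: 32 tricyclic bis-enone with the C10–C11 bond, via dilithium bis-enolate 31 (not isolated)
Conditions: LiN(iPr)2 (2.5 equiv), THF, −78 to −40 °C; CuCl2 (2.5 equiv), DMF, −78 to 0 °C, 0.005 M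
Reagents that add atoms: none
Why: Intramolecular oxidative coupling of a ketone bis-enolate, a reaction type that has closed three- and four-membered 1,2-diacyl rings: both carbonyls are enones with a single kinetic α′ site (C11H2 and C10H, the C9 enone having no γ-hydrogen because C6 is quaternary), so one bis-enolate forms, divalent copper oxidises it, and C10 and C11, held 1,3-cis on the cis-fused bicycle, can join only on the face that carries both, which sets quaternary C10 and C11.

Step 20
Reactants: 32 tricyclic bis-enone
Product: 34 tricyclic β-hydroxy ketone (7R), via C7 boronate 33 (not isolated)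
Conditions: B2pin2, CuCl (10 mol %), DPEphos, NaOtBu (15 mol %), MeOH, THF, rt; then NaBO3·4H2O, THF/H2O, rt
Reagents that add atoms: sodium perborate, [Na+].[Na+].O[B-]1(O)OO[B-](O)(O)OO1
Why: Copper-catalysed conjugate borylation followed by oxidation with retention, in which the boryl copper species adds to C7 of the less substituted enone (the β-carbon C3 of the other enone is fully substituted) from the face anti to the bulky CH2OTBDPS on C6 and syn to its CH3, which sets C7 again.

Step 21
Reactants: 34 tricyclic β-hydroxy ketone; 35 acetaldehyde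
Product: 36 C7 acetate C9 alcohol (7R,9R)
Conditions: SmI2 (30 mol %, premixed with 35), THF, −10 °C
Reagents that add atoms: none
Why: Evans–Tishchenko reduction, in which the hemiacetal formed from O7 and acetaldehyde delivers hydride intramolecularly to C9 inside a trivalent samarium chelate, giving the 1,3-anti alcohol at C9 and leaving the acetate on O7 in the same operation.

Step 22
Reactants: 36 C7 acetate C9 alcohol; 37 3-methylbut-2-enoyl chloride
Product: 38 C7 acetate C9 senecioate arm TBDPS ether
Conditions: pyridine, DMAP (cat.), CH2Cl2, 0 °C to rt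
Reagents that add atoms: none
Why: DMAP-catalysed acylation of the only free hydroxyl, run with pyridine and not a strong amine so that neither deconjugation of the acyl chloride through its vinylketene nor acetate migration sets in.

Step 23
Reactants: 38 C7 acetate C9 senecioate arm TBDPS ether
Product: 39 primary alcohol
Conditions: HF·pyridine, pyridine, THF, 0 °C to rt
Reagents that add atoms: none
Why: Buffered fluoride desilylation removes the TBDPS group without touching the two esters or the enone.

Step 24
Reactants: 39 primary alcohol; 40 angelic acid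
Product: 42 target CNP0179010.1, via mixed anhydride 41 (not isolated)
Conditions: 40, 2,4,6-trichlorobenzoyl chloride, Et3N, toluene, rt; then 39, toluene, 80 °C
Reagents that add atoms: none
Why: Yamaguchi-type mixed anhydride esterification without a nucleophilic catalyst transfers the angeloyl group to the primary alcohol without Z to E isomerisation, and placing it last spares the sensitive ester all other steps.

## Compound list

1 | methyl (R)-3-hydroxy-2-methylpropanoate | COC(=O)[C@H](C)CO | starting material
2 | (R)-3-hydroxy-N-methoxy-N,2-dimethylpropanamide | CON(C)C(=O)[C@H](C)CO | intermediate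
3 | (S)-3-iodo-N-methoxy-N,2-dimethylpropanamide | CON(C)C(=O)[C@H](C)CI | intermediate
4 | methyl but-2-ynoate | CC#CC(=O)OC | starting material
5 | methyl (Z)-3-iodobut-2-enoate | COC(=O)/C=C(/C)I | intermediate
6 | alkylzinc iodide from 3 | CON(C)C(=O)[C@H](C)C[Zn]I | intermediate
7 | methyl (2Z,5R)-6-[methoxy(methyl)amino]-3,5-dimethyl-6-oxohex-2-enoate | COC(=O)/C=C(/C)C[C@@H](C)C(=O)N(C)OC | intermediate
8 | vinylmagnesium bromide | C=C[Mg]Br | starting material
9 | methyl (2Z,5R)-3,5-dimethyl-6-oxoocta-2,7-dienoate | COC(=O)/C=C(/C)C[C@@H](C)C(=O)C=C | intermediate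
10 | methyl (2Z,5R)-3,5-dimethyl-6-oxo-8-(pinacolatoboryl)oct-2-enoate | COC(=O)/C=C(/C)C[C@@H](C)C(=O)CCB1OC(C)(C)C(C)(C)O1 | intermediate
11 | boryl dioxolane | COC(=O)/C=C(/C)C[C@@H](C)C1(CCB2OC(C)(C)C(C)(C)O2)OCCO1 | intermediate
12 | methyl (2Z,5R)-5-[2-(2-hydroxyethyl)-1,3-dioxolan-2-yl]-3-methylhex-2-enoate | COC(=O)/C=C(/C)C[C@@H](C)C1(CCO)OCCO1 | intermediate
13 | 2-methyl-2-vinyloxirane (racemic) | CC1(C=C)CO1 | starting material
14 | anti-1,3-diol (6R,7R,10R) | COC(=O)/C=C(/C)C[C@@H](C)C1(OCCO1)C[C@@H](O)[C@@](C)(CO)C=C | intermediate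
15 | β-hydroxy aldehyde (6S,7R,10R) | COC(=O)/C=C(/C)C[C@@H](C)C1(OCCO1)C[C@@H](O)[C@@](C)(C=O)C=C | intermediate
16 | C7 TBS ether aldehyde (6S,7R,10R) | COC(=O)/C=C(/C)C[C@@H](C)C1(OCCO1)C[C@@H](O[Si](C)(C)C(C)(C)C)[C@@](C)(C=O)C=C | intermediate
17 | methyl bis(2,2,2-trifluoroethyl)phosphonoacetate | COC(=O)CP(=O)(OCC(F)(F)F)OCC(F)(F)F | starting material
18 | bis-enoate with Z C5=C11 (6R,7R,10R) | COC(=O)/C=C(/C)C[C@@H](C)C1(OCCO1)C[C@@H](O[Si](C)(C)C(C)(C)C)[C@@](C)(/C=C\C(=O)OC)C=C | intermediate
19 | neopentyl aldehyde (arm CHO) | COC(=O)/C=C(/C)C[C@@H](C)C1(OCCO1)C[C@@H](O[Si](C)(C)C(C)(C)C)[C@@](C)(/C=C\C(=O)OC)C=O | intermediate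
20 | hydroxy Z-enoate (arm CH2OH) | COC(=O)/C=C(/C)C[C@@H](C)C1(OCCO1)C[C@@H](O[Si](C)(C)C(C)(C)C)[C@@](C)(/C=C\C(=O)OC)CO | intermediate
21 | α,β-unsaturated δ-lactone (6S,7R,10R) | COC(=O)/C=C(/C)C[C@@H](C)C1(OCCO1)C[C@@H](O[Si](C)(C)C(C)(C)C)[C@@]2(C)C=CC(=O)OC2 | intermediate
22 | lithium dienolate | CO/C(O[Li])=C/C(C)=C/[C@@H](C)C1(OCCO1)C[C@@H](O[Si](C)(C)C(C)(C)C)[C@@]2(C)C=CC(=O)OC2 | intermediate
23 | triene, key-step precursor (6S,7R,10R) | CO/C(O[Si](C)(C)C(C)(C)C)=C/C(C)=C/[C@@H](C)C1(OCCO1)C[C@@H](O[Si](C)(C)C(C)(C)C)[C@@]2(C)C=CC(=O)OC2 | intermediate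
24 | cis-fused cycloadduct, key-step product | CO[C@]1(O[Si](C)(C)C(C)(C)C)C=C(C)[C@H]2[C@H]3[C@@H]1C(=O)OC[C@@]3(C)[C@H](O[Si](C)(C)C(C)(C)C)CC4(OCCO4)[C@@H]2C | intermediate
25 | β-keto lactone | O=C1C=C(C)[C@H]2[C@H]3[C@@H]1C(=O)OC[C@@]3(C)[C@H](O[Si](C)(C)C(C)(C)C)CC4(OCCO4)[C@@H]2C | intermediate
26 | bicyclic enone alcohol | O=C1C=C(C)[C@H]2[C@@H](C1)[C@@](C)(CO)[C@H](O[Si](C)(C)C(C)(C)C)CC3(OCCO3)[C@@H]2C | intermediate
27 | arm TBDPS ether | O=C1C=C(C)[C@H]2[C@@H](C1)[C@@](C)(CO[Si](c3ccccc3)(c3ccccc3)C(C)(C)C)[C@H](O[Si](C)(C)C(C)(C)C)CC3(OCCO3)[C@@H]2C | intermediate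
28 | β-hydroxy ketone | O=C1C=C(C)[C@H]2[C@@H](C1)[C@@](C)(CO[Si](c3ccccc3)(c3ccccc3)C(C)(C)C)[C@H](O)CC(=O)[C@@H]2C | intermediate
29 | C7 mesylate | O=C1C=C(C)[C@H]2[C@@H](C1)[C@@](C)(CO[Si](c3ccccc3)(c3ccccc3)C(C)(C)C)[C@H](OS(C)(=O)=O)CC(=O)[C@@H]2C | intermediate
30 | bicyclic bis-enone | O=C1C=C(C)[C@H]2[C@@H](C1)[C@@](C)(CO[Si](c3ccccc3)(c3ccccc3)C(C)(C)C)C=CC(=O)[C@@H]2C | intermediate
31 | dilithium bis-enolate | [Li]OC1=C[C@@H]2[C@H](C(C)=C1)C(C)=C(O[Li])C=C[C@]2(C)CO[Si](c1ccccc1)(c1ccccc1)C(C)(C)C | intermediate
32 | tricyclic bis-enone | CC(C)(C)[Si](c1ccccc1)(c1ccccc1)OC[C@]1(C)[C@@H]2[C@H]3C(=O)C=C(C)[C@@H]2[C@@]3(C)C(=O)C=C1 | intermediate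
33 | C7 boronate | CC(C)(C)[Si](c1ccccc1)(c1ccccc1)OC[C@]1(C)[C@@H]2[C@H]3C(=O)C=C(C)[C@@H]2[C@@]3(C)C(=O)C[C@H]1B4OC(C)(C)C(C)(C)O4 | intermediate
34 | tricyclic β-hydroxy ketone | CC(C)(C)[Si](c1ccccc1)(c1ccccc1)OC[C@]1(C)[C@@H]2[C@H]3C(=O)C=C(C)[C@@H]2[C@@]3(C)C(=O)C[C@H]1O | intermediate
35 | acetaldehyde | CC=O | starting material
36 | C7 acetate C9 alcohol | CC(C)(C)[Si](c1ccccc1)(c1ccccc1)OC[C@]1(C)[C@@H]2[C@H]3C(=O)C=C(C)[C@@H]2[C@@]3(C)[C@H](O)C[C@H]1OC(C)=O | intermediate
37 | 3-methylbut-2-enoyl chloride | CC(C)=CC(=O)Cl | starting material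
38 | C7 acetate C9 senecioate arm TBDPS ether | CC(C)(C)[Si](c1ccccc1)(c1ccccc1)OC[C@]1(C)[C@@H]2[C@H]3C(=O)C=C(C)[C@@H]2[C@@]3(C)[C@H](OC(=O)C=C(C)C)C[C@H]1OC(C)=O | intermediate
39 | primary alcohol | OC[C@]1(C)[C@@H]2[C@H]3C(=O)C=C(C)[C@@H]2[C@@]3(C)[C@H](OC(=O)C=C(C)C)C[C@H]1OC(C)=O | intermediate
40 | angelic acid | C/C=C(/C)C(=O)O | starting material
41 | angelic 2,4,6-trichlorobenzoic mixed anhydride | C/C=C(/C)C(=O)OC(=O)c1c(Cl)cc(Cl)cc1Cl | intermediate
42 | CNP0179010.1 | C/C=C(/C)C(=O)OC[C@]1(C)[C@@H]2[C@H]3C(=O)C=C(C)[C@@H]2[C@@]3(C)[C@H](OC(=O)C=C(C)C)C[C@H]1OC(C)=O | target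

## Step count and risks

Total step count: 24. Longest linear sequence: 23 steps (1 to 42 through steps 1, 2 and 4 to 24). Step 3 is a one-step side branch.

**Step 14.** Closure through the five-atom tether is slow. Silyl migration, adventitious hydrolysis or oligomerisation of the ketene acetal may outrun the cycloaddition, and exo folding may erode the cis fusion.

**Step 19.** The strained four-membered ring closes slowly. Intermolecular coupling, proton transfer between enolate and product, or α-chlorination by the copper salt may therefore take over. The fallback replaces one-electron coupling by a two-electron sequence and sets out from 30. The bis-enolate (LiN(iPr)2) is trapped with Me3SiCl as the bis(trimethylsilyl dienol ether) F1. One equivalent of N-iodosuccinimide at −78 °C attacks the less hindered C11 terminus from the convex face and gives the α′-iodo enone that still carries the C9/C10 enol silane, F2. Anhydrous tris(dimethylamino)sulfonium difluorotrimethylsilicate at high dilution then unmasks the C10 enolate. This enolate displaces iodide in a carbonyl-activated SN2 reaction with no free C9 ketone present. The route is rejoined at 32.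

**Step 13.** Three processes may lower the content of reactive diene: competing deprotonation at the C3 methyl group, formation of the Z isomer at C3=C4, and C-silylation. The fallback separates isomer control from silylation and sets out from 21. Deprotonation (LiN(iPr)2, DMPU, −78 °C) followed by kinetic α-protonation with AcOH gives the deconjugated (E)-β,γ-unsaturated ester F3. This ester is stable and can be freed from isomers by chromatography. Its doubly activated C2H2 group is then deprotonated and silylated (LiN(iPr)2, TBSCl) without touching the alkene geometry. The route is rejoined at 23.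

Further compounds
F1 | step 19 | bis(trimethylsilyl dienol ether) of 30 | C[Si](C)(C)OC1=C[C@@H]2[C@H](C(C)=C1)C(C)=C(O[Si](C)(C)C)C=C[C@]2(C)CO[Si](c1ccccc1)(c1ccccc1)C(C)(C)C
F2 | step 19 | α′-iodo enone with C9/C10 enol silane | O=C1C=C(C)[C@@H]2C(C)=C(O[Si](C)(C)C)C=C[C@](C)(CO[Si](c3ccccc3)(c3ccccc3)C(C)(C)C)[C@@H]2[C@H]1I
F3 | step 13 | (E)-β,γ-unsaturated ester of 21 | COC(=O)C/C(C)=C/[C@@H](C)C1(OCCO1)C[C@@H](O[Si](C)(C)C(C)(C)C)[C@@]2(C)C=CC(=O)OC2
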